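By 72.0 h the reading of Saturday's flask gave 24.0 moles of product per mole of free catalyst charged, and I carried this turnover number through the reckoning for that flask at 4.0 d.

| flask | solid substrate | coupling partner | free catalyst | remark | time |
|---|---|---|---|---|---|
| Saturday's | 0.75 M | 0.975 M | 4.1 mM | the very flask that is asked about, followed so far |  |
| Tuesday's | 1.1 M | 0.975 M | 4.1 mM | run made earlier |  |
| flask | 0.75 M | 0.975 M | 4.1 mM |  | 4.0 d |

| run | time / h | product / % | solid substrate / % |
|---|---|---|---|
| Saturday's | 6.00 | 8.2 | 76.3 |
| Saturday's | 10.0 | 10.6 | 63.6 |
| Saturday's | 15.0 | 12.9 | 54.4 |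
| Saturday's | 20.0 | 12.1 | 47.3 |
| Saturday's | 30.0 | 12.4 | 41.9 |
| Saturday's | 48.0 | 13.0 | 38.3 |
| Saturday's | 72.0 | 13.1 | 38.5 |
| Tuesday's | 0.500 | 0 | 98.9 |
| Tuesday's | 0.833 | 1.0 | 96.1 |
| Tuesday's | 1.33 | 0.7 | 95.0 |
| Tuesday's | 2.00 | 1.6 | 93.9 |
| Tuesday's | 3.00 | 2.6 | 90.2 |
| Tuesday's | 5.00 | 5.3 | 85.9 |
| Tuesday's | 8.00 | 5.5 | 79.2 |

(scatter of a reading: 0.5 percentage points)

- solid substrate is a solid; its amount is given per volume of the solution
- what is taken out of product is counted as made
- the earlier runs were read with a standard deviation of 0.5 percentage points
- what may be going on: coupling partner + free catalyst -> catalyst intermediate A; starting material + catalyst intermediate A <-> catalyst intermediate B; catalyst intermediate B -> free catalyst + product; catalyst intermediate A -> spent catalyst; solid substrate <-> starting material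
- at the start none of the solid substrate is in solution
- additions bring no volume worth counting

- spring: at 4.0 d add coupling partner, 50.0 % of the amount charged, then wait 8.0 d
- winter: change nothing and wait 8.0 d more
- noon: at 4.0 d add free catalyst, 100 % of the amount charged, then wait 8.0 d
- dusk: at 4.0 d take out 90 % of the product then present, then wait 8.0 d

- product, in percent of the solid substrate first charged, at 4.0 d
- what to do for the largest gain in product; "none" if nothing gains more than 2 percentage points (spring / winter / noon / dusk / none)
- product present, with what was taken out counted in, in percent of the solid substrate first charged, after spring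
- product present, with what was taken out counted in, in percent of the solid substrate first charged, after winter

By the readings of Saturday's flask product came at 0.0102 M h⁻¹ up to 6.00 h and at 0.00450 M h⁻¹ from there up to 10.0 h, so the rate fell by a factor of 2.27. Yet I read the dissolved share, which is what neither lies as solid nor has become product, as rising on average from 7.75 % to 20.7 %, a factor of 2.67 upward. Taking the rate as proportional to the dissolved share and to the working catalyst, I read the working catalyst as having dropped by a factor of 6.07 between the middles of those intervals, which I read as a half-life of 1.92 h. By 48.0 h that is 25.0 halvings, so I expected Saturday's flask to stand near 13.1 % at 4.0 d and waiting to add nothing.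

The solid dissolved at much the same pace per litre at the two charges: Tuesday's flask had lost 0.229 M by 8.00 h, and the mean of Saturday's losses at 6.00 h and 10.0 h is 0.225 M. So I took the turnover number to carry across solid charges at these charges of free catalyst and coupling partner. A fresh catalyst charge, however, would meet 48.4 % dissolved, more than the 7.75 % of the first hours, so I expected it to earn more turnovers than the first charge.

The forecast gave 13.1 % at 4.0 d, 13.2 % after spring and 13.2 % after winter, and it chose noon, saying “Only fresh catalyst restarts it”, with perhaps 13 to 16 points more.

The flask gives 12.8 % at 4.0 d, 12.8 % after spring, 12.8 % after winter and noon as best, with a gain of 47 percentage points.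

    coupling partner + free catalyst → catalyst intermediate A (k = 73.0 M⁻¹ h⁻¹)
    starting material + catalyst intermediate A ⇌ catalyst intermediate B (K = 0.570 M⁻¹, k = 150 M⁻¹ h⁻¹)
    catalyst intermediate B → free catalyst + product (k = 3600 h⁻¹)
    catalyst intermediate A → spent catalyst (k = 0.380 h⁻¹)
    solid substrate ⇌ starting material, rate k5*(cs5 - [starting material]) while solid is left; crystals form when [starting material] > cs5 (solubility = 0.370 M, k = 0.100 h⁻¹)

At 8.23 h in the asked flask the forward capture of catalyst intermediate A by starting material ran at 63 times its loss to spent catalyst, above the 24.0 turnovers read for Saturday's run. In that flask spent catalyst was already 95.2 % of the catalyst at 9.60 h, when starting material stood at 24.1 %, against 48.7 % at 48.0 h. The neighbouring flask with 1.9 M of solid substrate reckons from 24.0 turnovers to 5.17 % and stands at 5.06 %.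

(The readings were computed on assumed constants, noise included.)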